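**Retrosynthetic overview** (prostanoid numbering: C1 lactone carbonyl, C4 lactone carbinol carbon, C5=C6, exocyclic C7=C8, C9 ketone, C10=C11, C12 quaternary C–OAc, C13–C20 octenyl chain)

1. The C12 acetate comes from the tertiary alcohol; the exocyclic C7=C8 bond comes from aldol condensation of the C8 enolate of a 4-silyloxy-4-octenylcyclopentenone with the C1–C7 (Z)-enal lactone.
2. The strategy rests on the carbocycle C8–C9–C10–C11–C12: a cyclopent-2-enone whose quaternary C12 carries both oxygen and the octenyl chain. This 4-alkyl-4-hydroxycyclopent-2-enone is the Piancatelli isomer of a 2-hydroxymethyl-5-octenylfuran (furan O becomes the C9 carbonyl O, the CH2OH carbon becomes C8, the octenyl-bearing furan carbon becomes C12), so C8–C12 is disconnected.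
3. The furan comes from furfuryl alcohol by C5 lithiation and SN2 allylation with (Z)-1-bromooct-2-ene.
4. The enal comes from an acyl-Sonogashira ynone: Noyori reduction sets C4, lactonisation closes the γ-lactone, Lindlar reduction sets 5Z.
5. Ring order: the γ-lactone is closed in the side-chain fragment (step 9), the cyclopentenone is formed from the furan (step 5), and the two are joined at C7=C8 (steps 12–13).

Key step: step 5

Assumption: the sense of induction of the chiral acid in step 5 cannot be derived from a model; the catalyst enantiomer that delivers the drawn configuration would be used, and any residual 12-epimer would be removed as a diastereomer after step 13 because the C1–C7 fragment is a single enantiomer.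

**Route**

Step 1
Reactants: 1 furfuryl alcohol (furan-2-ylmethanol)
Product: 2 tert-butyl(furan-2-ylmethoxy)dimethylsilane
Conditions: TBSCl, imidazole, CH2Cl2, 0 °C to rt
Reagents that add atoms: TBSCl, CC(C)(C)[Si](C)(C)Cl
Why: Standard silylation of a primary alcohol masks the acidic OH so that only ring lithiation occurs in step 3.

Step 2
Reactants: 3 (Z)-oct-2-en-1-ol
Product: 4 (Z)-1-bromooct-2-ene
Conditions: CBr4, PPh3, CH2Cl2, 0 °C; used at once
Reagents that add atoms: carbon tetrabromide, BrC(Br)(Br)Br
Why: Appel bromination replaces the primary allylic hydroxyl by SN2 displacement of the oxyphosphonium at low temperature, which leaves the Z alkene untouched.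

Step 3
Reactants: 2 tert-butyl(furan-2-ylmethoxy)dimethylsilane; 4 (Z)-1-bromooct-2-ene
Product: 6 tert-butyldimethyl({5-[(Z)-oct-2-en-1-yl]furan-2-yl}methoxy)silane, via 5-lithiofuran silyl ether 5 (not isolated)
Conditions: n-BuLi, THF, −78 to 0 °C; then 4, −78 °C to rt
Reagents that add atoms: n-BuLi, [Li]CCCC (lithium stays only in intermediate 5)
Why: The 2-substituted furan is lithiated at its free α-position and the furyllithium displaces the primary allylic bromide directly at the α-carbon (SN2 alkylation), so the Z geometry is carried over; copper is left out because organocopper species favour γ-attack.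

Step 4
Reactants: 6 tert-butyldimethyl({5-[(Z)-oct-2-en-1-yl]furan-2-yl}methoxy)silane
Product: 7 {5-[(Z)-oct-2-en-1-yl]furan-2-yl}methanol
Conditions: TBAF, THF, 0 °C
Reagents that add atoms: none
Why: Fluoride cleaves the primary TBS ether under non-acidic conditions, which matters because the 5-alkylfurfuryl alcohol is acid-labile.

Step 5
Reactants: 7 {5-[(Z)-oct-2-en-1-yl]furan-2-yl}methanol
Product: 9 (R)-4-hydroxy-4-[(Z)-oct-2-en-1-yl]cyclopent-2-en-1-one, via ring hemiketal 8 (not isolated)
Conditions: 3,3'-bis(2,4,6-triisopropylphenyl)-BINOL N-triflyl phosphoramide (10 mol %, its enantiomer chosen for the (R)-alcohol), H2O (5 equiv), toluene (0.05 M), 50 °C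
Reagents that add atoms: water, O
Why: Proposed new method: the strong chiral Brønsted acid ionises the primary furfuryl alcohol to the 5-alkyl-stabilised 2-methylenefuranium ion, water adds at the octenyl-bearing ring carbon (future C12) to give hemiketal 8, and 8 opens to the 1,4-dihydroxypentadienyl cation C8H2=C9(OH)–C10=C11–C12(OH)R+, which cyclises and loses a proton from the resulting oxyallyl cation to give the enone. The closest known reactions are the racemic Piancatelli rearrangement of 5-alkylfurfuryl alcohols to 4-alkyl-4-hydroxycyclopent-2-enones in hot dilute aqueous acid and the chiral-phosphoric-acid-catalysed aza-Piancatelli rearrangement, so only the enantioselective oxa-variant on a primary carbinol is new. The cyclopentenone ring is closed by thermal conrotatory 4π electrocyclisation, which forms the C8–C12 bond. C12 is the only new stereocentre (C8 is CH2) and its configuration follows solely from the sense of conrotation, which the chiral phosphoramide anion, hydrogen-bonded to the C9 and C12 hydroxyls of the otherwise achiral cation, is meant to bias towards the (R)-alcohol. The step needs water to attack the ring carbon (attack at the carbinyl carbon merely regenerates 7), no furan oligomerisation and no alkene migration; the 2,5-disubstitution blocks both nucleophilic furan α-positions, the quaternary C12 cannot undergo the usual isomerisation of 4-hydroxycyclopentenones, and the isolated Z-disubstituted alkene should not be protonated by a catalytic acid at this temperature.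

Step 6
Reactants: 9 (R)-4-hydroxy-4-[(Z)-oct-2-en-1-yl]cyclopent-2-en-1-one
Product: 10 (R)-4-[(Z)-oct-2-en-1-yl]-4-(triethylsilyloxy)cyclopent-2-en-1-one
Conditions: TESOTf, 2,6-lutidine, CH2Cl2, −78 °C
Reagents that add atoms: TESOTf, CC[Si](CC)(CC)OS(=O)(=O)C(F)(F)F
Why: The silyl triflate with a hindered pyridine base silylates the tertiary alcohol faster than it enolises the ketone, and the TES ether prevents retro-aldol ring opening of the β-hydroxy ketone under the basic conditions of step 12.

Step 7
Reactants: 11 methyl 4-chloro-4-oxobutanoate; 12 tert-butyldimethyl(prop-2-yn-1-yloxy)silane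
Product: 13 methyl 7-[(tert-butyldimethylsilyl)oxy]-4-oxohept-5-ynoate
Conditions: PdCl2(PPh3)2 (2 mol %), CuI (4 mol %), Et3N, THF, rt
Reagents that add atoms: none
Why: Acyl Sonogashira coupling of an acid chloride with a terminal alkyne gives the ynone without touching the methyl ester or the silyl ether.

Step 8
Reactants: 13 methyl 7-[(tert-butyldimethylsilyl)oxy]-4-oxohept-5-ynoate
Product: 14 methyl (4R)-7-[(tert-butyldimethylsilyl)oxy]-4-hydroxyhept-5-ynoate
Conditions: Ru[(R,R)-TsDPEN](p-cymene) (1 mol %), i-PrOH, rt
Reagents that add atoms: none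
Why: Noyori asymmetric transfer hydrogenation of an alkynyl ketone, in which the alkynyl group takes the place of the aryl group of the usual model, so the (R,R)-catalyst should deliver hydride to the face that gives the (R)-propargylic alcohol (future C4).

Step 9
Reactants: 14 methyl (4R)-7-[(tert-butyldimethylsilyl)oxy]-4-hydroxyhept-5-ynoate
Product: 16 (R)-5-(3-hydroxyprop-1-yn-1-yl)dihydrofuran-2(3H)-one, via desilylated diol ester 15 (not isolated)
Conditions: p-TsOH·H2O (5 mol %), MeOH, rt; then solvent exchange to toluene, 50 °C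
Reagents that add atoms: none
Why: Acid-catalysed methanolysis removes the primary TBS ether and, once methanol is removed, the γ-hydroxy ester closes to the five-membered lactone by intramolecular transesterification, with retention at C4 because its C–O bond is not broken.

Step 10
Reactants: 16 (R)-5-(3-hydroxyprop-1-yn-1-yl)dihydrofuran-2(3H)-one
Product: 17 (R)-5-[(Z)-3-hydroxyprop-1-en-1-yl]dihydrofuran-2(3H)-one
Conditions: H2 (1 atm), Lindlar catalyst, quinoline, EtOAc, rt
Reagents that add atoms: none
Why: Lindlar semi-hydrogenation adds H2 syn to the alkyne and stops at the Z alkene (future C5=C6); the lactone and the allylic C–O bonds are inert to the poisoned catalyst.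

Step 11
Reactants: 17 (R)-5-[(Z)-3-hydroxyprop-1-en-1-yl]dihydrofuran-2(3H)-one
Product: 18 (Z)-3-[(R)-5-oxotetrahydrofuran-2-yl]prop-2-enal
Conditions: Dess–Martin periodinane, NaHCO3, CH2Cl2, 0 °C, dark; used immediately
Reagents that add atoms: none
Why: Buffered Dess–Martin oxidation of the allylic alcohol is neutral and fast at 0 °C, so the Z-enal should form without isomerisation to the E isomer.

Step 12
Reactants: 10 (R)-4-[(Z)-oct-2-en-1-yl]-4-(triethylsilyloxy)cyclopent-2-en-1-one; 18 (Z)-3-[(R)-5-oxotetrahydrofuran-2-yl]prop-2-enal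
Product: 20 (4R,5Z,12S,14Z)-7-hydroxy-9-oxo-12-(triethylsilyloxy)prosta-5,10,14-trien-1,4-olide (C7/C8 diastereomer mixture), via lithium dienolate 19 (not isolated)
Conditions: LDA, THF, −78 °C; then 18, −78 °C; AcOH quench at −78 °C
Reagents that add atoms: LDA, CC(C)N([Li])C(C)C (lithium stays only in intermediate 19)
Why: Kinetic α'-deprotonation of the 4,4-disubstituted enone gives the cross-conjugated lithium dienolate (loss of silanolate would give an antiaromatic cyclopentadienone and should not compete at −78 °C), which adds 1,2 to the enal in a directed aldol addition; the C7 and C8 centres are left uncontrolled because both are removed in step 13.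

Step 13
Reactants: 20 (4R,5Z,12S,14Z)-7-hydroxy-9-oxo-12-(triethylsilyloxy)prosta-5,10,14-trien-1,4-olide
Product: 22 (4R,5Z,7E,12S,14Z)-9-oxo-12-(triethylsilyloxy)prosta-5,7,10,14-tetraen-1,4-olide, via C7 mesylate 21 (not isolated)
Conditions: MsCl, Et3N, CH2Cl2, −20 °C; then DBU, −20 to 0 °C, dark
Reagents that add atoms: MsCl, CS(=O)(=O)Cl (the mesyl group stays only in intermediate 21)
Why: Mesylation of the β-hydroxy ketone and E1cB elimination form the exocyclic C7=C8 alkene, and the 7E isomer (C6 anti to the C9 carbonyl) should predominate as the thermodynamically preferred geometry of 2-alkylidenecyclopentenones, any 7Z isomer or 12-epimer being removed by chromatography.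

Step 14
Reactants: 22 (4R,5Z,7E,12S,14Z)-9-oxo-12-(triethylsilyloxy)prosta-5,7,10,14-tetraen-1,4-olide
Product: 23 (4R,5Z,7E,12S,14Z)-12-hydroxy-9-oxoprosta-5,7,10,14-tetraen-1,4-olide
Conditions: HF·pyridine, pyridine, THF, 0 °C to rt, dark
Reagents that add atoms: none
Why: Fluoride cleaves the tertiary TES ether under buffered, weakly acidic conditions that leave the lactone, the cross-conjugated dienone and both Z alkenes unchanged.

Step 15
Reactants: 23 (4R,5Z,7E,12S,14Z)-12-hydroxy-9-oxoprosta-5,7,10,14-tetraen-1,4-olide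
Product: 24 clavulolactone I, (4R,5Z,7E,12S,14Z)-12-acetoxy-9-oxoprosta-5,7,10,14-tetraen-1,4-olide
Conditions: Ac2O, DMAP, Et3N, CH2Cl2, rt, dark
Reagents that add atoms: acetic anhydride, CC(=O)OC(C)=O
Why: DMAP-catalysed acylation of the hindered tertiary alcohol; C12 has no adjacent enolisable hydrogen and its C–O bond is not broken, so its configuration is retained.

**Compound list**

1 | furfuryl alcohol (furan-2-ylmethanol) | OCc1ccco1 | starting material
2 | tert-butyl(furan-2-ylmethoxy)dimethylsilane | CC(C)(C)[Si](C)(C)OCc1ccco1 | intermediate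
3 | (Z)-oct-2-en-1-ol | CCCCC/C=C\CO | starting material
4 | (Z)-1-bromooct-2-ene | CCCCC/C=C\CBr | intermediate
5 | {5-[(tert-butyldimethylsilyloxy)methyl]furan-2-yl}lithium (formed in situ, not isolated) | [Li]c1ccc(CO[Si](C)(C)C(C)(C)C)o1 | intermediate
6 | tert-butyldimethyl({5-[(Z)-oct-2-en-1-yl]furan-2-yl}methoxy)silane | CCCCC/C=C\Cc1ccc(CO[Si](C)(C)C(C)(C)C)o1 | intermediate
7 | {5-[(Z)-oct-2-en-1-yl]furan-2-yl}methanol | CCCCC/C=C\Cc1ccc(CO)o1 | intermediate
8 | 5-methylidene-2-[(Z)-oct-2-en-1-yl]-2,5-dihydrofuran-2-ol (formed in situ, not isolated) | CCCCC/C=C\CC1(O)C=CC(=C)O1 | intermediate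
9 | (R)-4-hydroxy-4-[(Z)-oct-2-en-1-yl]cyclopent-2-en-1-one | CCCCC/C=C\C[C@]1(O)C=CC(=O)C1 | intermediate
10 | (R)-4-[(Z)-oct-2-en-1-yl]-4-(triethylsilyloxy)cyclopent-2-en-1-one | CCCCC/C=C\C[C@]1(O[Si](CC)(CC)CC)C=CC(=O)C1 | intermediate
11 | methyl 4-chloro-4-oxobutanoate | COC(=O)CCC(Cl)=O | starting material
12 | tert-butyldimethyl(prop-2-yn-1-yloxy)silane | C#CCO[Si](C)(C)C(C)(C)C | starting material
13 | methyl 7-[(tert-butyldimethylsilyl)oxy]-4-oxohept-5-ynoate | COC(=O)CCC(=O)C#CCO[Si](C)(C)C(C)(C)C | intermediate
14 | methyl (4R)-7-[(tert-butyldimethylsilyl)oxy]-4-hydroxyhept-5-ynoate | COC(=O)CC[C@@H](O)C#CCO[Si](C)(C)C(C)(C)C | intermediate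
15 | methyl (4R)-4,7-dihydroxyhept-5-ynoate (formed in situ, not isolated) | COC(=O)CC[C@@H](O)C#CCO | intermediate
16 | (R)-5-(3-hydroxyprop-1-yn-1-yl)dihydrofuran-2(3H)-one | OCC#C[C@H]1CCC(=O)O1 | intermediate
17 | (R)-5-[(Z)-3-hydroxyprop-1-en-1-yl]dihydrofuran-2(3H)-one | OC/C=C\[C@H]1CCC(=O)O1 | intermediate
18 | (Z)-3-[(R)-5-oxotetrahydrofuran-2-yl]prop-2-enal | O=C/C=C\[C@H]1CCC(=O)O1 | intermediate
19 | lithium (S)-3-[(Z)-oct-2-en-1-yl]-3-(triethylsilyloxy)cyclopenta-1,4-dien-1-olate (formed in situ, not isolated) | CCCCC/C=C\C[C@]1(O[Si](CC)(CC)CC)C=CC(O[Li])=C1 | intermediate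
20 | (4R,5Z,12S,14Z)-7-hydroxy-9-oxo-12-(triethylsilyloxy)prosta-5,10,14-trien-1,4-olide, mixture at C7 and C8 | CCCCC/C=C\C[C@]1(O[Si](CC)(CC)CC)C=CC(=O)C1C(O)/C=C\[C@H]1CCC(=O)O1 | intermediate
21 | 7-methanesulfonate of 20 (formed in situ, not isolated) | CCCCC/C=C\C[C@]1(O[Si](CC)(CC)CC)C=CC(=O)C1C(OS(C)(=O)=O)/C=C\[C@H]1CCC(=O)O1 | intermediate
22 | (4R,5Z,7E,12S,14Z)-9-oxo-12-(triethylsilyloxy)prosta-5,7,10,14-tetraen-1,4-olide | CCCCC/C=C\C[C@]1(O[Si](CC)(CC)CC)C=CC(=O)/C1=C/C=C\[C@H]1CCC(=O)O1 | intermediate
23 | (4R,5Z,7E,12S,14Z)-12-hydroxy-9-oxoprosta-5,7,10,14-tetraen-1,4-olide | CCCCC/C=C\C[C@]1(O)C=CC(=O)/C1=C/C=C\[C@H]1CCC(=O)O1 | intermediate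
24 | clavulolactone I, (R)-5-[(1Z,3E)-3-{(S)-2-acetoxy-2-[(Z)-oct-2-en-1-yl]-5-oxocyclopent-3-en-1-ylidene}prop-1-en-1-yl]dihydrofuran-2(3H)-one | CCCCC/C=C\C[C@]1(OC(C)=O)C=CC(=O)/C1=C/C=C\[C@H]1CCC(=O)O1 | target

**Step count**

Total: 15 steps. Longest linear sequence: 9 steps (steps 1, 3, 4, 5, 6, 12, 13, 14, 15; the side-chain branch through steps 7–11 is equally long).

**Steps most likely to fail**

Step 5 (proposed new method). The primary furfuryl alcohol may not ionise under conditions mild enough to keep a tight chiral ion pair. The water needed as nucleophile may solvate the cation and wash out the torquoselectivity. The ring-opened oxocarbenium ion may lose a proton at C13, which would move the chain alkene into conjugation. Fallback, setting out from 7 and returning at 9: 7 would be rearranged under the established achiral Piancatelli conditions for 5-alkylfurfuryl alcohols (ZnCl2 in refluxing aqueous dioxane, or hot dilute aqueous acid) to racemic 4-hydroxy-4-[(Z)-oct-2-en-1-yl]cyclopent-2-en-1-one F1. F1 would be resolved by preparative chromatography on a chiral stationary phase into 9 and (S)-4-hydroxy-4-[(Z)-oct-2-en-1-yl]cyclopent-2-en-1-one F2, which is discarded.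

Step 12 (with the elimination of step 13). The basic dienolate may deprotonate the Z-enal at its γ-position or isomerise it to the E-enal before it adds, and the 5Z geometry may erode further during mesylation and E1cB elimination. Fallback, setting out from 16 and dienolate 19 and returning at 22: 16 would be oxidised with Dess–Martin periodinane to 3-[(R)-5-oxotetrahydrofuran-2-yl]prop-2-ynal F3, which has no alkene geometry to lose. Addition of 19 would give the propargylic aldol (4R,12S,14Z)-7-hydroxy-9-oxo-12-(triethylsilyloxy)prosta-10,14-dien-5-yn-1,4-olide F4. Mesylation to the 7-methanesulfonate of the propargylic aldol F5 and DBU elimination would give the enynone (4R,7E,12S,14Z)-9-oxo-12-(triethylsilyloxy)prosta-7,10,14-trien-5-yn-1,4-olide F6. Lindlar semi-hydrogenation of its only triple bond would then create the 5Z alkene last and deliver 22.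

Step 3. The furyllithium may attack the allylic bromide at its γ-carbon (SN2'), or undergo lithium–bromine exchange followed by Wurtz-type coupling, and the bromide may lose its Z geometry before it reacts. Fallback, setting out from lithiofuran 5 and returning at 6: 5 would open ethylene oxide (BF3·OEt2, THF, −78 °C) to give 2-{5-[(tert-butyldimethylsilyloxy)methyl]furan-2-yl}ethan-1-ol F7. Buffered Dess–Martin oxidation would give 2-{5-[(tert-butyldimethylsilyloxy)methyl]furan-2-yl}acetaldehyde F8. A salt-free Wittig reaction with hexylidenetriphenylphosphorane F9 (from hexyltriphenylphosphonium bromide and NaHMDS, THF, −78 °C) would then build the Z alkene of 6 directly, so that no allylic electrophile is needed.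

**Further compounds**

F1 | step 5 | racemic 4-hydroxy-4-[(Z)-oct-2-en-1-yl]cyclopent-2-en-1-one | CCCCC/C=C\CC1(O)C=CC(=O)C1
F2 | step 5 | (S)-4-hydroxy-4-[(Z)-oct-2-en-1-yl]cyclopent-2-en-1-one | CCCCC/C=C\C[C@@]1(O)C=CC(=O)C1
F3 | step 12 | 3-[(R)-5-oxotetrahydrofuran-2-yl]prop-2-ynal | O=CC#C[C@H]1CCC(=O)O1
F4 | step 12 | (4R,12S,14Z)-7-hydroxy-9-oxo-12-(triethylsilyloxy)prosta-10,14-dien-5-yn-1,4-olide, mixture at C7 and C8 | CCCCC/C=C\C[C@]1(O[Si](CC)(CC)CC)C=CC(=O)C1C(O)C#C[C@H]1CCC(=O)O1
F5 | step 12 | 7-methanesulfonate of the propargylic aldol F4 | CCCCC/C=C\C[C@]1(O[Si](CC)(CC)CC)C=CC(=O)C1C(OS(C)(=O)=O)C#C[C@H]1CCC(=O)O1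
F6 | step 12 | (4R,7E,12S,14Z)-9-oxo-12-(triethylsilyloxy)prosta-7,10,14-trien-5-yn-1,4-olide | CCCCC/C=C\C[C@]1(O[Si](CC)(CC)CC)C=CC(=O)/C1=C/C#C[C@H]1CCC(=O)O1
F7 | step 3 | 2-{5-[(tert-butyldimethylsilyloxy)methyl]furan-2-yl}ethan-1-ol | OCCc1ccc(CO[Si](C)(C)C(C)(C)C)o1
F8 | step 3 | 2-{5-[(tert-butyldimethylsilyloxy)methyl]furan-2-yl}acetaldehyde | O=CCc1ccc(CO[Si](C)(C)C(C)(C)C)o1
F9 | step 3 | hexylidenetriphenylphosphorane | CCCCCC=P(c1ccccc1)(c1ccccc1)c1ccccc1
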